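The chroman is cut at C2–C3, C3–C4 and O1–C8a. What remains of ring B on the side-chain half, O1–C2(CH3) with the whole C1'–C12' triene chain, is (5E,9E)-farnesylacetone, whose carbonyl oxygen is the future O1. A catalytic enantioselective sulfur-ylide methylenation of this methyl ketone adds C3, forms C2–C3 and sets C2 (R) in one operation, parking O1, C2 and C3 in a temporary oxirane. The precursor is therefore the achiral C18 ketone itself. A benzylic Grignard reagent carrying ring A and C4 then opens the oxirane at C3, and ring B is closed at the quinone level through O1–C8a without touching C2.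

Key step: step 3

Numbering: chroman numbering is used (O1, C2, C3, C4, C4a, C5 to C8, C8a; side chain C1' to C12' from C2); ring A is the benzene ring, ring B the dihydropyran ring.

Assumption: the (R)-binaphthol-derived catalyst is taken, by analogy with simple alkyl methyl ketones, to send CH2 to the Si face of the C2 carbonyl; if the sense of induction proves opposite, the antipodal binaphthol is used and nothing else changes.

Step 1
Reactants: 1 (2E,6E)-farnesyl bromide; 2 ethyl acetoacetate
Product: 5 (5E,9E)-farnesylacetone, via keto ester 3 (not isolated), via keto acid 4 (not isolated)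
Conditions: 2 (1.5 equiv), NaH, THF, 0 °C; 1, 0 °C to rt; then aq. NaOH, MeOH, 50 °C; then aq. HCl to pH 3, 50 °C
Reagents that add atoms: none
Why: Acetoacetic ester ketone synthesis: the sodium enolate of 2, used in excess to suppress dialkylation, should displace the primary allylic bromide by SN2 attack with both E alkenes untouched, after which saponification and decarboxylation of the β-keto acid unmask the methyl ketone; no stereocentre is formed.

Step 2
Reactants: 6 trimethylsulfoxonium iodide
Product: 7 dimethyloxosulfonium methylide (THF stock solution, titrated and used directly)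
Conditions: NaH (0.95 equiv), THF, reflux; filtered under argon
Reagents that add atoms: none
Why: Deprotonation of the sulfoxonium salt by NaH (Corey–Chaykovsky ylide generation) should give the stabilised ylide as a hydride-free solution, so that no achiral base is left to enolise the ketone or to compete with the chiral catalyst in step 3.

Step 3
Reactants: 5 (5E,9E)-farnesylacetone; 7 dimethyloxosulfonium methylide
Product: 8 (R)-2-methyl-2-[(3E,7E)-4,8,12-trimethyltrideca-3,7,11-trien-1-yl]oxirane
Conditions: 7 (1.2 equiv), LaLi3[(R)-binaphthoxide]3 (5 mol %), tris(2,4,6-trimethoxyphenyl)phosphine oxide (5 mol %), 5 Å molecular sieves, THF, rt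
Reagents that add atoms: none
Why: This is a catalytic asymmetric Corey–Chaykovsky epoxidation, the closest known reaction type being the lanthanum–lithium binaphthoxide-catalysed methylene transfer from this ylide to simple alkyl methyl ketones. The trivalent lanthanum centre, made more crowded by the phosphine oxide, should bind the C2 carbonyl while a lithium binaphthoxide arm positions the ylide, so that the ylide carbon adds to the Si face of C2 (O > chain CH2 > CH3) and forms the C2–C3 bond. The betaine alkoxide then displaces dimethyl sulfoxide from C3 in a 3-exo-tet closure, which makes the oxirane O1–C2–C3 and turns the carbonyl oxygen into the future O1. The new stereocentre C2 is set (R) by the chiral binaphthoxide pocket alone, since the substrate has no other stereocentre. The step needs enantioface selection between a methyl group and an unbranched chain CH2, a size difference this catalyst class reads well, and chemoselectivity for C=O, which is secured because the three unactivated trisubstituted alkenes are inert to a nucleophilic sulfur ylide. Keeping the ylide near one equivalent at room temperature should prevent a second methylene transfer that would expand the oxirane to an oxetane.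

Step 4
Reactants: 9 1,4-dimethoxy-2,5-dimethylbenzene
Product: 10 1-(chloromethyl)-2,5-dimethoxy-3,6-dimethylbenzene
Conditions: (CH2O)n (1.0 equiv), HCl gas, AcOH, 40 °C, stopped at partial conversion
Reagents that add atoms: paraformaldehyde (formaldehyde source), C=O; hydrogen chloride, Cl
Why: Blanc chloromethylation of an electron-rich arene: the two free ring positions are equivalent and each lies ortho to a methoxy group, so only one regioisomer can form, and limiting formaldehyde and conversion should hold back a second chloromethylation and diarylmethane formation (the reaction is run in a closed, scrubbed apparatus because bis(chloromethyl) ether can form).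

Step 5
Reactants: 10 1-(chloromethyl)-2,5-dimethoxy-3,6-dimethylbenzene; 8 (R)-oxirane
Product: 12 (3R,6E,10E)-1-(2,5-dimethoxy-3,6-dimethylphenyl)-3,7,11,15-tetramethylhexadeca-6,10,14-trien-3-ol, via benzylic Grignard reagent 11 (not isolated)
Conditions: 10 (1.6 equiv), Mg turnings, THF, 0 °C, slow addition; then CuI (10 mol %), 8, −30 to 0 °C; aq. NH4Cl
Reagents that add atoms: none
Why: Copper-catalysed Grignard opening of a 2,2-disubstituted oxirane: the benzylic organocopper species should attack the unhindered C3 methylene in SN2 fashion, so C3–C4 forms while the C2–O1 bond and the C2 configuration stay untouched, and the two ortho substituents on the arene block the abnormal ortho-attack pathway of benzylic Grignard reagents.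

Step 6
Reactants: 12 tertiary alcohol
Product: 13 2-[(3R,6E,10E)-3-hydroxy-3,7,11,15-tetramethylhexadeca-6,10,14-trien-1-yl]-3,6-dimethylcyclohexa-2,5-diene-1,4-dione
Conditions: (NH4)2Ce(NO3)6 (2.5 equiv), MeCN/H2O, 0 °C
Reagents that add atoms: water, O
Why: Oxidative demethylation of a hydroquinone dimethyl ether by tetravalent cerium: single-electron oxidation of the electron-rich arene and capture of the radical cation by water should release both methoxy groups as methanol and give the para-quinone, while the isolated trisubstituted alkenes and the tertiary alcohol, which are much harder to oxidise, survive and the carbinol stereocentre is not involved.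

Step 7
Reactants: 13 hydroxy quinone
Product: 15 (R)-β-tocotrienol, via hydroquinone 14 (not isolated)
Conditions: Na2S2O4, EtOAc/H2O, rt; organic phase dried and concentrated; then TsOH·H2O (10 mol %), 13 (5 mol %), toluene, 40 °C, N2
Reagents that add atoms: none
Why: Retentive cyclodehydration of a γ-hydroxyalkyl hydroquinone by a quinone–hydroquinone redox chain: the small amount of quinone 13 should close reversibly to the C8a hemiketal by 6-exo-trig addition of the tertiary hydroxyl to the C8a carbonyl, acid then ionises the hemiketal to an aryloxonium ion that hydroquinone 14 reduces to the chromanol while regenerating 13, so O1–C8a forms, the C2–O1 bond is never broken and C2 stays (R).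

Compound list
1 | (2E,6E)-farnesyl bromide | CC(C)=CCC/C(C)=C/CC/C(C)=C/CBr | starting material
2 | ethyl acetoacetate | CCOC(=O)CC(C)=O | starting material
3 | ethyl (4E,8E)-2-acetyl-5,9,13-trimethyltetradeca-4,8,12-trienoate (racemic) | CC(C)=CCC/C(C)=C/CC/C(C)=C/CC(C(C)=O)C(=O)OCC | intermediate
4 | (4E,8E)-2-acetyl-5,9,13-trimethyltetradeca-4,8,12-trienoic acid (racemic) | CC(C)=CCC/C(C)=C/CC/C(C)=C/CC(C(C)=O)C(=O)O | intermediate
5 | (5E,9E)-farnesylacetone, (5E,9E)-6,10,14-trimethylpentadeca-5,9,13-trien-2-one | CC(C)=CCC/C(C)=C/CC/C(C)=C/CCC(C)=O | intermediate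
6 | trimethylsulfoxonium iodide | C[S+](C)(C)=O.[I-] | starting material
7 | dimethyloxosulfonium methylide | C[S+](C)(=O)[CH2-] | intermediate
8 | (R)-2-methyl-2-[(3E,7E)-4,8,12-trimethyltrideca-3,7,11-trien-1-yl]oxirane | CC(C)=CCC/C(C)=C/CC/C(C)=C/CC[C@]1(C)CO1 | intermediate
9 | 1,4-dimethoxy-2,5-dimethylbenzene | COc1cc(C)c(OC)cc1C | starting material
10 | 1-(chloromethyl)-2,5-dimethoxy-3,6-dimethylbenzene | COc1cc(C)c(OC)c(CCl)c1C | intermediate
11 | (2,5-dimethoxy-3,6-dimethylbenzyl)magnesium chloride | COc1cc(C)c(OC)c(C[Mg]Cl)c1C | intermediate
12 | (3R,6E,10E)-1-(2,5-dimethoxy-3,6-dimethylphenyl)-3,7,11,15-tetramethylhexadeca-6,10,14-trien-3-ol | CC(C)=CCC/C(C)=C/CC/C(C)=C/CC[C@@](C)(O)CCc1c(C)c(OC)cc(C)c1OC | intermediate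
13 | 2-[(3R,6E,10E)-3-hydroxy-3,7,11,15-tetramethylhexadeca-6,10,14-trien-1-yl]-3,6-dimethylcyclohexa-2,5-diene-1,4-dione | CC(C)=CCC/C(C)=C/CC/C(C)=C/CC[C@@](C)(O)CCC1=C(C)C(=O)C=C(C)C1=O | intermediate
14 | 2-[(3R,6E,10E)-3-hydroxy-3,7,11,15-tetramethylhexadeca-6,10,14-trien-1-yl]-3,6-dimethylbenzene-1,4-diol | CC(C)=CCC/C(C)=C/CC/C(C)=C/CC[C@@](C)(O)CCc1c(C)c(O)cc(C)c1O | intermediate
15 | (R)-β-tocotrienol, (2R)-2,5,8-trimethyl-2-[(3E,7E)-4,8,12-trimethyltrideca-3,7,11-trien-1-yl]-3,4-dihydro-2H-chromen-6-ol | CC(C)=CCC/C(C)=C/CC/C(C)=C/CC[C@]1(C)CCc2c(C)c(O)cc(C)c2O1 | target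

Total step count: 7. Longest linear sequence: 5 steps (steps 1, 3, 5, 6, 7).

Steps most likely to fail

Step 3. The catalyst may discriminate poorly between the methyl group and the flexible chain, or the basic ylide may enolise the ketone and leave the reaction incomplete. The fallback sets out from 1 and comes back at 8, with C2 set by a tartrate instead of the binaphthoxide catalyst. The dianion of 2-methylprop-2-en-1-ol (n-BuLi, TMEDA) is alkylated at its allylic carbon with 1 to give (5E,9E)-6,10,14-trimethyl-2-methylidenepentadeca-5,9,13-trien-1-ol F1. Sharpless asymmetric epoxidation (Ti(OiPr)4, D-(−)-diethyl tartrate, t-BuOOH, 4 Å molecular sieves, CH2Cl2, −20 °C) is directed by the hydroxyl group and so leaves the three remote alkenes alone. By analogy with 2-methylprop-2-en-1-ol it should give [(2R)-2-[(3E,7E)-4,8,12-trimethyltrideca-3,7,11-trien-1-yl]oxiran-2-yl]methanol F2. LiAlH4 (THF, 0 °C) opens this oxirane at its unsubstituted CH2, which becomes the C2 methyl group, to give (2R,5E,9E)-2,6,10,14-tetramethylpentadeca-5,9,13-triene-1,2-diol F3. Tosylation of the primary hydroxyl (TsCl, pyridine) gives (2R,5E,9E)-2-hydroxy-2,6,10,14-tetramethylpentadeca-5,9,13-trien-1-yl 4-methylbenzenesulfonate F4, and K2CO3 in methanol closes it to 8 with the tertiary C–O bond intact.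

Step 7. Acid may trigger cation–olefin cyclisation or hydration of the triene, and if the redox chain stalls, ionisation at C2 would cause elimination or loss of configuration. The fallback sets out from 13 and comes back at 15; it closes the ring first, at the quinone oxidation level, and reduces afterwards. Quinone 13 is stirred with trimethyl orthoformate and a trace of pyridinium p-toluenesulfonate in methanol at rt, which should trap the C8a hemiketal as the cyclic mixed ketal (2R)-8a-methoxy-2,5,8-trimethyl-2-[(3E,7E)-4,8,12-trimethyltrideca-3,7,11-trien-1-yl]-2,3,4,8a-tetrahydro-6H-chromen-6-one F5 (either C8a epimer serves). This ketal is then reduced with ascorbic acid in aqueous ethanol at rt, where two-electron reduction of the dienone and loss of methanol from C8a should aromatise ring A to 15. C2 keeps its oxygen throughout, and the triene never meets acid and heat together.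

Step 5. Wurtz-type homocoupling may consume the electron-rich benzylic halide while the Grignard reagent forms, and magnesium chloride may rearrange the 2,2-disubstituted oxirane to an aldehyde or open it to a chlorohydrin before the copper-mediated attack occurs. The fallback sets out from 8 and comes back at 12; it takes C4 from the ylide and attaches ring A as an aryl anion, so the bond formed is C4–C4a and no benzylic organometallic is needed. Oxirane 8 is warmed with a further equivalent of 7 (t-BuOH/THF, 50 °C), which opens it at C3 and recloses by 4-exo-tet loss of dimethyl sulfoxide to (2R)-2-methyl-2-[(3E,7E)-4,8,12-trimethyltrideca-3,7,11-trien-1-yl]oxetane F6. Arene 9 is brominated (NBS, MeCN) to 1-bromo-2,5-dimethoxy-3,6-dimethylbenzene F7, and bromine–lithium exchange (n-BuLi, THF, −78 °C) gives (2,5-dimethoxy-3,6-dimethylphenyl)lithium F8. Addition of F6 and BF3·OEt2 at −78 °C should open the oxetane at its unhindered O–CH2 carbon and give 12 after work-up.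

Further compounds
F1 | step 3 | (5E,9E)-6,10,14-trimethyl-2-methylidenepentadeca-5,9,13-trien-1-ol | CC(C)=CCC/C(C)=C/CC/C(C)=C/CCC(=C)CO
F2 | step 3 | [(2R)-2-[(3E,7E)-4,8,12-trimethyltrideca-3,7,11-trien-1-yl]oxiran-2-yl]methanol | CC(C)=CCC/C(C)=C/CC/C(C)=C/CC[C@@]1(CO)CO1
F3 | step 3 | (2R,5E,9E)-2,6,10,14-tetramethylpentadeca-5,9,13-triene-1,2-diol | CC(C)=CCC/C(C)=C/CC/C(C)=C/CC[C@](O)(C)CO
F4 | step 3 | (2R,5E,9E)-2-hydroxy-2,6,10,14-tetramethylpentadeca-5,9,13-trien-1-yl 4-methylbenzenesulfonate | CC(C)=CCC/C(C)=C/CC/C(C)=C/CC[C@](O)(C)COS(=O)(=O)c1ccc(C)cc1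
F5 | step 7 | (2R)-8a-methoxy-2,5,8-trimethyl-2-[(3E,7E)-4,8,12-trimethyltrideca-3,7,11-trien-1-yl]-2,3,4,8a-tetrahydro-6H-chromen-6-one (C8a epimers) | CC(C)=CCC/C(C)=C/CC/C(C)=C/CC[C@]1(C)CCC2=C(C)C(=O)C=C(C)C2(OC)O1
F6 | step 5 | (2R)-2-methyl-2-[(3E,7E)-4,8,12-trimethyltrideca-3,7,11-trien-1-yl]oxetane | CC(C)=CCC/C(C)=C/CC/C(C)=C/CC[C@]1(C)CCO1
F7 | step 5 | 1-bromo-2,5-dimethoxy-3,6-dimethylbenzene | COc1cc(C)c(OC)c(Br)c1C
F8 | step 5 | (2,5-dimethoxy-3,6-dimethylphenyl)lithium | COc1cc(C)c(OC)c([Li])c1C
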